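## Structural features

The target is one benzene ring with four substituents in a 1,2,3,5 arrangement: a carboxylic acid at C1, a free phenol at C2, a methyl ether at C4 and a thirteen-carbon chain at C6, with hydrogen at C3 and C5. The chain is attached through a benzylic CH2 (C1'), carries a ketone at C2' and ends, after eleven more methylene groups, in a primary alcohol at C13'. There is no second ring and no stereocentre, so no relative configuration has to be set. The carboxyl carbon and the C2' ketone are 1,5-related through C1, C6 and C1', so the compound is the ring-opened form of an 8-hydroxy-6-methoxyisocoumarin and can close and dehydrate back to it under acid. The electron-rich salicylic acid can also lose CO2 when heated in acid. The carboxyl group sits between two ortho substituents, so a plain ester at C1 would be slow to saponify. The real difficulty is regiochemical: OH and OMe must be placed meta to each other and told apart, the carboxyl must lie between the OH and the chain, and the carbonyl must be at C2' and not at C1'. The key step uses the fact that C2–C3–C4–C5 is a four-carbon unit oxygenated at C2 and C4, while C1–C6 is a two-carbon unit that carries the carboxyl group and a chain whose C1'–C2' can be held at the alkyne oxidation level.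

## Logic of the disconnections

**16 to 15.** The carboxyl carbon is joined to the oxygen on C2', so the bond broken in the forward direction is the acyl–oxygen bond of the lactone in 15. An acid that is δ to a ketone is the hydrolysed form of an enol lactone, and cutting here stores the hindered acid and the benzylic ketone in one stable ring. The gain is that neither a free acid nor a free ketone is carried through the synthesis. The demand is that hydroxide opens the ring and that the acidification is gentle enough not to re-close it.

**15 to 13 (through 14).** The ring O–C3 bond of the pyranone (O–C2' of the chain) is cut and the terminal O–Si bond is restored. The C3=C4 enol ether is an alkyne C1'≡C2' to which the ester oxygen has added, so the ketone is carried as an alkyne and its position is fixed by the size of the ring that forms. The gain is a linear alkynyl side chain and a simple methyl ester. The demand is 6-endo closure onto C2' in preference to 5-exo closure onto C1', with the silyl ether removed in the same flask.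

**13 to 3 and 10 (through 11 and 12).** The ring bonds C1–C2 and C5–C6 are cut. The oxygenated four-carbon unit becomes the diene and the two-carbon unit becomes the ester-conjugated triple bond of a diynoate. The gain is the largest in the route: the tetrasubstituted arene and the OH/OMe distinction fall apart into two acyclic pieces. The demand is threefold: the CH2 end of the diene must meet the β-carbon of the ynoate, the triple bond next to the ester must react and not the distal one, and aromatisation must expel methanol and not silanol.

**10 to 8 (through 9).** The bond between the ester carbonyl carbon and C2 of the diynoate is cut, giving a diynyl anion and a chloroformate. Cutting here avoids a copper–amine coupling with a propiolate, which amines attack, and makes the electrophilic diynoate only just before it is used. The demand is clean silicon-to-lithium exchange at the remaining silylated terminus and no addition of the anion to the product.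

**8 to 5 and 6 (through 7).** The C(sp)–C(sp3) bond between the diyne and the eleven-carbon chain is cut. All four sp carbons then come from one purchasable block whose two silyl ends are unmasked one at a time, so no diyne cross-coupling is needed. The demand is an SN2 reaction of a moderately nucleophilic diynyl anion on a primary bromide, with only one silyl group removed.

**5 to 4.** The O–Si bond is cut. A free hydroxyl would quench the organolithium reagents and consume the silyl ketene acetal diene. The demand is trivial.

**3 to 2 to 1.** The O–Si bond of the ketene acetal and then the enol ether C–O bond are cut, leading back to a commodity β-keto ester. The demand is deprotonation at the γ-methyl group and silylation on oxygen.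

## Other disconnections considered

**Alternative 1:** The cut runs through C3–C4 and C5–C6. In the forward step the 2-pyrone A1 (ester at pyrone C5, methoxy at C4, ketal-protected chain at C6) would be heated with 1,1-dimethoxyethene A2. The CH2 of A2 would bond to pyrone C6 and its acetal carbon to pyrone C3, and the bridged lactone would lose CO2 and then methanol to give benzoate A3.

- In its favour: the ester and the chain are already on the pyrone, the polarity of the two partners leaves one regiochemical outcome, and only one π-bond can react. On site selectivity this alternative is better than the chosen plan. The C2' carbonyl is present from the start as a dioxolane, so no alkyne hydration has to be steered, which is also better.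
- Against it: both ring oxygens arrive as methyl ethers, so the ether ortho to the ester must be cleaved selectively with a Lewis acid that the dioxolane and silyl ether may not tolerate. The doubly ortho-substituted methyl ester must be saponified directly. A1 itself needs a multi-step synthesis.
- Comparison: mechanistically the two plans are equals, both being thermal cycloaddition–aromatisation sequences. Structurally the chosen plan delivers the OH/OMe distinction and turns the ester into a lactone without extra steps. On step economy Alternative 1 should be longer both before and after its key step.

**Alternative 2:** Three bonds are cut at once: C6–C1', C1–carboxyl and O–C2'. In the forward step CsF would release 3,5-dimethoxybenzyne A5 from silyl triflate A4. The copper acetylide from alkyne A6 and (IPr)CuCl, chloro[1,3-bis(2,6-diisopropylphenyl)imidazol-2-ylidene]copper, would add to the aryne carbon remote from the flanking methoxy group. The aryl copper would take up carbon dioxide A7 at the neighbouring carbon, and the carboxylate would close onto the alkyne to give isocoumarin A8.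

- In its favour: convergence is the best of all plans, since one operation forms three bonds and the lactone ring. The known bias of 3-alkoxy arynes places the carboxyl between oxygen and chain as required. A6 is two steps from 5. On convergence, and on step count if A4 is bought, this alternative equals or beats the chosen plan.
- Against it: several pathways compete in one flask, namely carboxylation of the acetylide without the aryne, alkynylation of the aryne without CO2 uptake, and 5-exo closure. A4 takes several steps if it has to be made. A8 has two methyl ethers, so a selective demethylation at the peri oxygen is needed before the final opening.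
- Comparison: the chosen plan has a two-component key step with one polarity-matched orientation and no demethylation. Alternative 2 has the more ambitious mechanism and the higher risk, and the arene is bought instead of built.

**Alternative 3:** Only C1–C6 is cut. In the forward step diketo-dioxinone A9 would form its dienolate with Et3N, C5 of the dioxinone would attack the distal ketone, and dehydration would give benzodioxinone A10.

- In its favour: the conditions are the mildest of all plans, which is better than the chosen plan's heating. The single free phenol can be methylated without ambiguity and the other oxygen stays in the acetonide, so the oxygen differentiation is equal to that of the chosen plan. The acid is released from an activated acetal ester and not from a hindered ester, and the C2' ketone is pre-installed.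
- Against it: A9 is a masked polyketone that needs successive acylations of a dioxinone dienolate with a ketal-bearing acid derivative, through tautomeric and sensitive intermediates. After the key step, methylation, dioxinone opening, deketalisation and desilylation follow, and the acidic deketalisation would act on a keto acid that tends to lactonise.
- Comparison: the aldol aromatisation is as reliable as the cycloaddition. The route should be clearly longer, and the final acid exposure is harsher than the cold acidification of the chosen plan.

Key step: step 6

Remarks on the chemistry:
- The side chain of 16 has eleven CH2 groups beyond C2', so the dienophile must be the sixteen-carbon diynoate 10, a hexadeca-2,4-diynoate with the silyl ether on C16. A fifteen-carbon diynoate would give a chain one carbon short.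
- Diene 3 is used as the isomer mixture formed on silylation, because the geometry at the ketene acetal carbon disappears on aromatisation.
- The target 16 is taken as the open keto acid, not its lactol.

## Route

Step 1
Reactants: 1 methyl acetoacetate (methyl 3-oxobutanoate)
Product: 2 methyl (E)-3-methoxybut-2-enoate
Conditions: HC(OMe)3, H2SO4 (cat.), MeOH, rt; then distillation
Reagents that add atoms: trimethyl orthoformate, COC(OC)OC
Why: Acid-catalysed O-methyl enol ether formation of a β-keto ester, with the orthoester as methyl donor and water scavenger; conjugation with the ester makes the (E)-enol ether the stable product, and its geometry does not matter later.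

Step 2
Reactants: 2 methyl (E)-3-methoxybut-2-enoate
Product: 3 1,3-dimethoxy-1-(trimethylsilyloxy)buta-1,3-diene (mixture of isomers at the ketene acetal carbon)
Conditions: LiN(i-Pr)2, THF, −78 °C; Me3SiCl, −78 °C to rt; filtration under N2, distillation
Reagents that add atoms: chlorotrimethylsilane, C[Si](C)(C)Cl
Why: The amide base removes a proton from the γ-methyl group, the only acidic C–H of this vinylogous carbonate, and the extended enolate is silylated on oxygen; this is silyl ketene acetal formation, the standard entry to 1,1,3-trioxygenated dienes.

Step 3
Reactants: 4 11-bromoundecan-1-ol
Product: 5 (11-bromoundecyloxy)(tert-butyl)dimethylsilane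
Conditions: t-BuMe2SiCl, imidazole, CH2Cl2, 0 °C to rt
Reagents that add atoms: tert-butyldimethylsilyl chloride, CC(C)(C)[Si](C)(C)Cl
Why: Imidazole-mediated silylation of a primary alcohol; the bromide is untouched and the silyl ether should tolerate the organolithium and thermal steps ahead.

Step 4
Reactants: 5 (11-bromoundecyloxy)(tert-butyl)dimethylsilane; 6 1,4-bis(trimethylsilyl)buta-1,3-diyne
Product: 8 tert-butyldimethyl{[15-(trimethylsilyl)pentadeca-12,14-diyn-1-yl]oxy}silane, via lithium (trimethylsilyl)butadiynide 7 (not isolated)
Conditions: 6, MeLi·LiBr (1.0 equiv), THF, −78 °C to rt; then 5, DMPU, Bu4NI (cat.), 0 °C to rt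
Reagents that add atoms: none
Why: MeLi·LiBr cleaves one alkynyl C–Si bond of 6, and the anion formed deactivates the second silyl group; the diynyl lithium 7 then displaces the primary bromide of 5 in the dipolar medium, an acetylide SN2 alkylation helped by iodide exchange.

Step 5
Reactants: 8 tert-butyldimethyl{[15-(trimethylsilyl)pentadeca-12,14-diyn-1-yl]oxy}silane
Product: 10 methyl 16-(tert-butyldimethylsilyloxy)hexadeca-2,4-diynoate, via lithium diynide 9 (not isolated)
Conditions: MeLi·LiBr, THF, −78 °C to rt; then cannulated into ClCO2Me (excess), THF, −78 to 0 °C
Reagents that add atoms: methyl chloroformate, COC(=O)Cl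
Why: The same silicon-to-lithium exchange unmasks the second diyne terminus, and inverse addition of diynyl lithium 9 to excess chloroformate at low temperature gives the ynoate by acyl substitution while keeping the anion away from the product; the alkyl silyl ether is inert to MeLi at these temperatures.

Step 6
Reactants: 3 1,3-dimethoxy-1-(trimethylsilyloxy)buta-1,3-diene; 10 methyl 16-(tert-butyldimethylsilyloxy)hexadeca-2,4-diynoate
Product: 13 methyl 6-[13-(tert-butyldimethylsilyloxy)tridec-1-yn-1-yl]-2-hydroxy-4-methoxybenzoate, via cyclohexa-1,4-diene adduct 11 (not isolated), via aryl trimethylsilyl ether 12 (not isolated)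
Conditions: 3 (2–3 equiv), PhMe, 100–110 °C, sealed tube; then 0.5 M aq. citric acid, THF, rt
Reagents that add atoms: none
Why: Diene 3, raised in energy by three oxygen donors, and ynoate 10, lowered by the ester and the second alkyne, should react in a normal-demand, strongly asynchronous Diels–Alder cycloaddition, the closest known type being the resorcylate synthesis from 1-alkoxy-1-silyloxy-3-oxygenated butadienes and alkynoates. The CH2 terminus of 3, which has the largest HOMO coefficient, bonds to C3 of 10 (ring bond C5–C6) and the ketene acetal carbon bonds to C2 (ring bond C1–C2), so the one new ring, the carbocycle, is closed by an intermolecular (4+2) cycloaddition. Adduct 11 is a cyclohexa-1,4-diene with a methyl silyl ketal at C2 and a CH2 at C5, and 1,4-elimination of methanol, driven by aromatisation, gives aryl silyl ether 12. Dilute citric acid then hydrolyses the aryl O–SiMe3 bond, which is far more labile than the primary O–Si(t-Bu)Me2 bond, and leaves the phenol hydrogen-bonded to the ester. The only stereocentre formed, the ketal carbon of 11, is racemic and disappears on aromatisation, so no stereocontrol is needed. Regioselectivity is secured by the ester, which makes C3 the electrophilic β-carbon that meets the nucleophilic CH2 terminus. Site selectivity for C2≡C3 over C4≡C5 is secured by direct conjugation with the ester, which takes up the charge developing at C2 as an ester allenolate, and by the slim alkynyl group on C3, whereas the distal triple bond carries the long alkyl chain on the carbon that would have to meet the diene. Methanol is expected to leave in preference to silanol because the silyl group stays on oxygen under neutral anhydrous heating, as is usual for mixed methyl silyl ketene acetal dienes, and this fixes OH at C2 and OMe at C4 without protecting-group work.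

Step 7
Reactants: 13 methyl 6-[13-(tert-butyldimethylsilyloxy)tridec-1-yn-1-yl]-2-hydroxy-4-methoxybenzoate
Product: 15 8-hydroxy-3-(11-hydroxyundecyl)-6-methoxy-1H-isochromen-1-one, via silyl ether isocoumarin 14 (not isolated)
Conditions: AuCl3 (5 mol %), MeCN/H2O (20:1), 50 °C; then 1 M aq. HCl, rt
Reagents that add atoms: water, O
Why: AuCl3 activates the alkyne as a π-acid, and the ester carbonyl oxygen, made electron-rich by the ortho OH and para OMe, attacks the alkyl-bearing carbon C2' in a 6-endo-dig oxycyclisation, a known reaction of 2-alkynylbenzoates. Water adds to the 1-methoxyisochromenylium intermediate and methanol is lost, so the lactone carbonyl oxygen comes from water; the dilute HCl then hydrolyses the primary silyl ether of 14.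

Step 8
Reactants: 15 8-hydroxy-3-(11-hydroxyundecyl)-6-methoxy-1H-isochromen-1-one
Product: 16 2-hydroxy-6-(13-hydroxy-2-oxotridecyl)-4-methoxybenzoic acid
Conditions: KOH (2 M aq.), EtOH, 50 °C; then 1 M HCl to pH 3, 0 °C, extraction with EtOAc
Reagents that add atoms: potassium hydroxide, [K+].[OH-]
Why: Hydroxide adds to the enol lactone carbonyl and the ring opens to the enolate of the C2' ketone (saponification of an enol ester), so the hindered acid and the ketone are released together. The acidification is kept cold and stops at pH 3 because the keto acid can re-close and dehydrate, or decarboxylate, under stronger acid or heat.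

## Compound list

1 | methyl acetoacetate (methyl 3-oxobutanoate) | COC(=O)CC(C)=O | starting material
2 | methyl (E)-3-methoxybut-2-enoate | COC(=O)/C=C(\C)OC | intermediate
3 | 1,3-dimethoxy-1-(trimethylsilyloxy)buta-1,3-diene | C=C(OC)C=C(OC)O[Si](C)(C)C | intermediate
4 | 11-bromoundecan-1-ol | OCCCCCCCCCCCBr | starting material
5 | (11-bromoundecyloxy)(tert-butyl)dimethylsilane | CC(C)(C)[Si](C)(C)OCCCCCCCCCCCBr | intermediate
6 | 1,4-bis(trimethylsilyl)buta-1,3-diyne | C[Si](C)(C)C#CC#C[Si](C)(C)C | starting material
7 | lithium 4-(trimethylsilyl)buta-1,3-diyn-1-ide | [Li]C#CC#C[Si](C)(C)C | intermediate (not isolated)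
8 | tert-butyldimethyl{[15-(trimethylsilyl)pentadeca-12,14-diyn-1-yl]oxy}silane | C[Si](C)(C)C#CC#CCCCCCCCCCCCO[Si](C)(C)C(C)(C)C | intermediate
9 | lithium 15-(tert-butyldimethylsilyloxy)pentadeca-1,3-diyn-1-ide | [Li]C#CC#CCCCCCCCCCCCO[Si](C)(C)C(C)(C)C | intermediate (not isolated)
10 | methyl 16-(tert-butyldimethylsilyloxy)hexadeca-2,4-diynoate | COC(=O)C#CC#CCCCCCCCCCCCO[Si](C)(C)C(C)(C)C | intermediate
11 | methyl 2-[13-(tert-butyldimethylsilyloxy)tridec-1-yn-1-yl]-4,6-dimethoxy-6-(trimethylsilyloxy)cyclohexa-1,4-diene-1-carboxylate (racemic) | COC(=O)C1=C(C#CCCCCCCCCCCCO[Si](C)(C)C(C)(C)C)CC(OC)=CC1(OC)O[Si](C)(C)C | intermediate (not isolated)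
12 | methyl 2-[13-(tert-butyldimethylsilyloxy)tridec-1-yn-1-yl]-4-methoxy-6-(trimethylsilyloxy)benzoate | COC(=O)c1c(O[Si](C)(C)C)cc(OC)cc1C#CCCCCCCCCCCCO[Si](C)(C)C(C)(C)C | intermediate (not isolated)
13 | methyl 6-[13-(tert-butyldimethylsilyloxy)tridec-1-yn-1-yl]-2-hydroxy-4-methoxybenzoate | COC(=O)c1c(O)cc(OC)cc1C#CCCCCCCCCCCCO[Si](C)(C)C(C)(C)C | intermediate
14 | 3-[11-(tert-butyldimethylsilyloxy)undecyl]-8-hydroxy-6-methoxy-1H-isochromen-1-one | COc1cc(O)c2c(c1)C=C(CCCCCCCCCCCO[Si](C)(C)C(C)(C)C)OC2=O | intermediate (not isolated)
15 | 8-hydroxy-3-(11-hydroxyundecyl)-6-methoxy-1H-isochromen-1-one | COc1cc(O)c2c(c1)C=C(CCCCCCCCCCCO)OC2=O | intermediate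
16 | 2-hydroxy-6-(13-hydroxy-2-oxotridecyl)-4-methoxybenzoic acid | COc1cc(O)c(C(=O)O)c(CC(=O)CCCCCCCCCCCO)c1 | target

## Step count and least certain steps

Total step count: 8. Longest linear sequence: 6 steps (steps 3, 4, 5, 6, 7 and 8, from 4 to 16). The diene branch (steps 1 and 2) joins at step 6.

**Step 6 (key step).** Three processes could go wrong.
- The CH2 terminus of the diene may add in a conjugate sense to the δ-carbon of the diynoate, or cycloaddition may occur across the distal triple bond, because the second alkyne extends the acceptor system.
- The moisture-sensitive diene may decompose thermally or by protonation before it reacts.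
- Aromatisation may proceed by loss of silanol instead of methanol, which would erase the OH/OMe distinction.

Fallback: buy the arene and attach the side chain by cross-coupling. It sets out from 5, which is homologated with LiC≡CH·H2NCH2CH2NH2 in DMSO to tert-butyldimethyl(tridec-12-yn-1-yloxy)silane F1. Purchasable methyl 2,6-dihydroxy-4-methoxybenzoate F2 is mono-triflated ((CF3SO2)2O, pyridine, CH2Cl2, −78 to 0 °C) to methyl 2-hydroxy-4-methoxy-6-(trifluoromethylsulfonyloxy)benzoate F3; the second hydroxyl is hydrogen-bonded to the ester and should resist a second sulfonylation. Sonogashira coupling of F3 with F1 (Pd(PPh3)2Cl2, CuI, Et3N, DMF, 60 °C) comes back to the route at 13.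

**Step 4.** The charge-delocalised diynyl anion is a weaker nucleophile than a simple acetylide, so the SN2 reaction may be sluggish. Elimination of HBr from the bromide, or a second desilylation followed by double alkylation, could then compete.

Fallback: build the diyne by cross-coupling. It sets out from 5, goes through the same terminal alkyne tert-butyldimethyl(tridec-12-yn-1-yloxy)silane F1 (LiC≡CH·H2NCH2CH2NH2, DMSO), then bromination at the alkyne terminus (N-bromosuccinimide, AgNO3 cat., acetone) to [(13-bromotridec-12-yn-1-yl)oxy](tert-butyl)dimethylsilane F4. Coupling of F4 with ethynyltrimethylsilane under anhydrous Pd/Cu conditions (Pd(PPh3)2Cl2, CuI, i-Pr2NH, THF), which leave the C–Si bond alone, comes back at 8.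

**Step 5.** The diynyl lithium or residual MeLi may add to the newly formed, highly electrophilic diynoate at the carbonyl or in a conjugate sense. Incomplete C–Si cleavage would leave starting material that is hard to separate.

Fallback: introduce the ester carbon without an organolithium. It sets out from 8, which is protodesilylated (K2CO3, MeOH, 0 °C) to tert-butyldimethyl(pentadeca-12,14-diyn-1-yloxy)silane F5. Carboxylative esterification of the acidic diyne C–H (Cs2CO3, AgI cat., CO2 at 1 atm, DMF; then MeI in the same flask) comes back at 10.

**Step 7.** Closure may occur in the 5-exo mode at C1' to give an alkylidene phthalide, which on opening would put the carbonyl at the wrong carbon. Gold-catalysed hydration of the alkyne without ester participation is a second risk.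

Fallback: let a free carboxylic acid be the nucleophile. It sets out from 13, which is saponified (KOH, EtOH/H2O, 70 °C) to 2-[13-(tert-butyldimethylsilyloxy)tridec-1-yn-1-yl]-6-hydroxy-4-methoxybenzoic acid F6. Brønsted acid-catalysed closure of F6 (CF3SO3H cat., CH2Cl2, 0 °C to rt), a setting in which 6-endo closure of 2-alkynylbenzoic acids is the expected course, followed by 1 M HCl in THF to remove the silyl group, comes back at 15.

## Further compounds

F1 | step 6 | tert-butyldimethyl(tridec-12-yn-1-yloxy)silane | C#CCCCCCCCCCCCO[Si](C)(C)C(C)(C)C
F2 | step 6 | methyl 2,6-dihydroxy-4-methoxybenzoate | COC(=O)c1c(O)cc(OC)cc1O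
F3 | step 6 | methyl 2-hydroxy-4-methoxy-6-(trifluoromethylsulfonyloxy)benzoate | COC(=O)c1c(O)cc(OC)cc1OS(=O)(=O)C(F)(F)F
F4 | step 4 | [(13-bromotridec-12-yn-1-yl)oxy](tert-butyl)dimethylsilane | BrC#CCCCCCCCCCCCO[Si](C)(C)C(C)(C)C
F5 | step 5 | tert-butyldimethyl(pentadeca-12,14-diyn-1-yloxy)silane | C#CC#CCCCCCCCCCCCO[Si](C)(C)C(C)(C)C
F6 | step 7 | 2-[13-(tert-butyldimethylsilyloxy)tridec-1-yn-1-yl]-6-hydroxy-4-methoxybenzoic acid | COc1cc(O)c(C(=O)O)c(C#CCCCCCCCCCCCO[Si](C)(C)C(C)(C)C)c1
A1 | alternative 1 | methyl 6-({2-[11-(tert-butyldimethylsilyloxy)undecyl]-1,3-dioxolan-2-yl}methyl)-4-methoxy-2-oxo-2H-pyran-5-carboxylate | COC(=O)C1=C(CC2(CCCCCCCCCCCO[Si](C)(C)C(C)(C)C)OCCO2)OC(=O)C=C1OC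
A2 | alternative 1 | 1,1-dimethoxyethene | C=C(OC)OC
A3 | alternative 1 | methyl 2-({2-[11-(tert-butyldimethylsilyloxy)undecyl]-1,3-dioxolan-2-yl}methyl)-4,6-dimethoxybenzoate | COC(=O)c1c(OC)cc(OC)cc1CC1(CCCCCCCCCCCO[Si](C)(C)C(C)(C)C)OCCO1
A4 | alternative 2 | 3,5-dimethoxy-2-(trimethylsilyl)phenyl trifluoromethanesulfonate | COc1cc(OC)c([Si](C)(C)C)c(OS(=O)(=O)C(F)(F)F)c1
A5 | alternative 2 | 3,5-dimethoxybenzyne (1,2-didehydro-3,5-dimethoxybenzene) | COC1=CC(OC)=CC#C1
A6 | alternative 2 | tert-butyldimethyl(tridec-12-yn-1-yloxy)silane | C#CCCCCCCCCCCCO[Si](C)(C)C(C)(C)C
A7 | alternative 2 | carbon dioxide | O=C=O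
A8 | alternative 2 | 3-[11-(tert-butyldimethylsilyloxy)undecyl]-6,8-dimethoxy-1H-isochromen-1-one | COc1cc(OC)c2c(c1)C=C(CCCCCCCCCCCO[Si](C)(C)C(C)(C)C)OC2=O
A9 | alternative 3 | 6-(5-{2-[11-(tert-butyldimethylsilyloxy)undecyl]-1,3-dioxolan-2-yl}-2,4-dioxopentyl)-2,2-dimethyl-4H-1,3-dioxin-4-one | CC1(C)OC(CC(=O)CC(=O)CC2(CCCCCCCCCCCO[Si](C)(C)C(C)(C)C)OCCO2)=CC(=O)O1
A10 | alternative 3 | 5-({2-[11-(tert-butyldimethylsilyloxy)undecyl]-1,3-dioxolan-2-yl}methyl)-7-hydroxy-2,2-dimethyl-4H-1,3-benzodioxin-4-one | CC1(C)Oc2cc(O)cc(CC3(CCCCCCCCCCCO[Si](C)(C)C(C)(C)C)OCCO3)c2C(=O)O1
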